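**Plan**

1. Numbering: trione ring C1(benzoyl)–C2(=O)–C3–C4(=O)–C5(geranyl)–C9(=O); bridge C5–C6–C7–C8(Me2)–C1; link C7–C10–C11–C3; cyclopentane C3–C11–C12(Me2)–C13(CMe2OH)–C14. The carbocycle C5–C6–C7–C8–C1–C9 has its ketone C9 between two bridgeheads and CMe2 (C8) next to C1. This is the retron of a 2-silyloxybutadiene (C6=C5–C9=C1) adding to a β,β-dimethyl enone (C7=C8, carbonyl C10) that hangs on C5 through C4–C3–C11–C10.
2. Retrosynthetic cuts, in order: C1–COPh; C1–C2 (Claisen); C5–geranyl; C10=O restored; C6–C7 and C1–C8 (type 2 intramolecular Diels–Alder); C4–C5 (Morita–Baylis–Hillman); C3–C4 (aldol); C11–C10 (conjugate addition); ring bond C3=C11 (metathesis); C13–C14 (auxiliary alkylation).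
3. Forward: cyclopentene ester 14 → C11 and C3 substituents → enone arm and silyloxydiene arm → cycloaddition closes the cyclohexene and the seven-membered ring → C10 deoxygenation and C5 geranylation → Claisen closure of the trione ring (homoadamantane) → C1 benzoylation, desilylation, C4 oxidation.
4. Stereochemistry: C13 from the oxazolidinone alkylation; C11 by cuprate addition anti to the C13 side chain; C3 by aldol anti to the C11 vinyl group; C7 in the cycloaddition from the trans-disubstituted cyclopentane tether; C5 and C1 are bridgeheads fixed by the cage.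

Key step: step 18

Assumption (chemistry): the C4 carbinol centre made in step 15 is not controlled and is drawn as one epimer; either epimer (or the mixture) converges on the C4 ketone in step 25. Descriptors in parentheses use the core numbering of the plan.

**Route**

Step 1
Reactants: 1 3,3-dimethylpent-4-enoic acid; 2 (4S)-4-benzyl-1,3-oxazolidin-2-one
Product: 4 (4S)-4-benzyl-3-(3,3-dimethylpent-4-enoyl)-1,3-oxazolidin-2-one, via mixed pivalic anhydride 3 (not isolated)
Conditions: pivaloyl chloride, Et3N, THF, −20 °C; then 2, LiCl, −20 °C → rt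
Reagents that add atoms: none
Why: N-acylation of the oxazolidinone by the mixed anhydride, which is attacked at its less hindered acyl carbon, avoids a strong base.

Step 2
Reactants: 4 (4S)-4-benzyl-3-(3,3-dimethylpent-4-enoyl)-1,3-oxazolidin-2-one; 5 2,3-dibromoprop-1-ene
Product: 7 (4S)-4-benzyl-3-[(2S)-2-(2-bromoprop-2-en-1-yl)-3,3-dimethylpent-4-enoyl]-1,3-oxazolidin-2-one, via sodium enolate 6 (not isolated)
Conditions: NaN(SiMe3)2, THF, −78 °C; then 5, −78 → −40 °C
Reagents that add atoms: none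
Why: Evans alkylation, in which the chelated (Z)-enolate takes the reactive allylic bromide on the face away from the benzyl group and so sets C13 as (S).

Step 3
Reactants: 7 (4S)-4-benzyl-3-[(2S)-2-(2-bromoprop-2-en-1-yl)-3,3-dimethylpent-4-enoyl]-1,3-oxazolidin-2-one
Product: 8 methyl (2S)-2-(2-bromoprop-2-en-1-yl)-3,3-dimethylpent-4-enoate
Conditions: MeMgBr (1.2 equiv) in MeOH (gives MeOMgBr), CH2Cl2, 0 °C → rt
Reagents that add atoms: methanol, CO
Why: transesterification with bromomagnesium methoxide attacks the exocyclic imide carbonyl and should release the auxiliary without epimerising C13.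

Step 4
Reactants: 8 methyl (2S)-2-(2-bromoprop-2-en-1-yl)-3,3-dimethylpent-4-enoate
Product: 10 (3S)-3-(2-bromoprop-2-en-1-yl)-2,4,4-trimethylhex-5-en-2-ol, via methyl ketone 9 (not isolated)
Conditions: MeMgBr (4 equiv), THF, 0 → 40 °C
Reagents that add atoms: methylmagnesium bromide, C[Mg]Br
Why: double Grignard addition to the ester gives the tertiary carbinol of the side chain, and the vinyl bromide is inert to MeMgBr.

Step 5
Reactants: 10 (3S)-3-(2-bromoprop-2-en-1-yl)-2,4,4-trimethylhex-5-en-2-ol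
Product: 11 {[(3S)-3-(2-bromoprop-2-en-1-yl)-2,4,4-trimethylhex-5-en-2-yl]oxy}triethylsilane
Conditions: Et3SiOTf, 2,6-lutidine, CH2Cl2, −78 → 0 °C
Reagents that add atoms: triethylsilyl trifluoromethanesulfonate, CC[Si](CC)(CC)OS(=O)(=O)C(F)(F)F
Why: silylation of the hindered tertiary alcohol with the silyl triflate gives an ether that should last through the organometallic, oxidative and Lewis-acid steps up to step 24.

Step 6
Reactants: 11 {[(3S)-3-(2-bromoprop-2-en-1-yl)-2,4,4-trimethylhex-5-en-2-yl]oxy}triethylsilane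
Product: 13 methyl (4S)-5,5-dimethyl-2-methylidene-4-[2-(triethylsilyloxy)propan-2-yl]hept-6-enoate, via vinyllithium 12 (not isolated)
Conditions: t-BuLi (2.1 equiv), Et2O, −78 °C; then ClCO2Me, −78 °C
Reagents that add atoms: methyl chloroformate, COC(=O)Cl
Why: bromine–lithium exchange and acylation of the vinyllithium with the chloroformate give the 2-substituted acrylate that carries C3 and C2.

Step 7
Reactants: 13 methyl (4S)-5,5-dimethyl-2-methylidene-4-[2-(triethylsilyloxy)propan-2-yl]hept-6-enoate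
Product: 14 methyl (4S)-3,3-dimethyl-4-[2-(triethylsilyloxy)propan-2-yl]cyclopent-1-ene-1-carboxylate
Conditions: second-generation Grubbs catalyst (H2IMes)(PCy3)Cl2Ru=CHPh (5 mol %), toluene, 80 °C
Reagents that add atoms: none
Why: ring-closing metathesis to a five-membered ring, helped by the gem-dimethyl group, should give the conjugated cyclopentene ester (C3=C11) with loss of ethene.

Step 8
Reactants: 14 methyl (4S)-3,3-dimethyl-4-[2-(triethylsilyloxy)propan-2-yl]cyclopent-1-ene-1-carboxylate
Product: 16 methyl (1R,2S,4S)-2-ethenyl-3,3-dimethyl-4-[2-(triethylsilyloxy)propan-2-yl]cyclopentane-1-carboxylate, via silyl ketene acetal 15 (not isolated)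
Conditions: CH2=CHMgBr, CuBr·SMe2 (10 mol %), Me3SiCl, THF, −78 → −30 °C; then AcOH, H2O, THF, 0 °C
Reagents that add atoms: vinylmagnesium bromide, C=C[Mg]Br
Why: copper-catalysed conjugate addition accelerated by Me3SiCl should deliver the vinyl group (C10) to C11 on the ring face opposite the bulky C13 side chain, which sets C11; C3 is flattened again in step 9.

Step 9
Reactants: 16 methyl (1R,2S,4S)-2-ethenyl-3,3-dimethyl-4-[2-(triethylsilyloxy)propan-2-yl]cyclopentane-1-carboxylate
Product: 18 methyl (1S,2R,4S)-2-ethenyl-1-(hydroxymethyl)-3,3-dimethyl-4-[2-(triethylsilyloxy)propan-2-yl]cyclopentane-1-carboxylate, via lithium enolate 17 (not isolated)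
Conditions: LiN(i-Pr)2, THF, −78 °C; then CH2O (gas, from cracked paraformaldehyde), −78 → −20 °C
Reagents that add atoms: formaldehyde, C=O
Why: aldol reaction of the ester enolate with formaldehyde, in which the electrophile enters C3 anti to the adjacent C11 vinyl group, sets the quaternary C3 with CO2Me (C2) cis and CH2OH (C4) trans to C10.

Step 10
Reactants: 18 methyl (1S,2R,4S)-2-ethenyl-1-(hydroxymethyl)-3,3-dimethyl-4-[2-(triethylsilyloxy)propan-2-yl]cyclopentane-1-carboxylate
Product: 20 methyl 2-formyl-1-(hydroxymethyl)-3,3-dimethyl-4-[2-(triethylsilyloxy)propan-2-yl]cyclopentane-1-carboxylate (C10 formyl cis to CO2Me; trans to the C13 side chain), via ozonide 19 (not isolated)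
Conditions: O3, CH2Cl2, −78 °C; then PPh3, −78 °C → rt
Reagents that add atoms: ozone, [O-][O+]=O
Why: ozonolysis of the only alkene with reductive work-up gives the C10 aldehyde, and no stereocentre is touched.

Step 11
Reactants: 20 methyl 2-formyl-1-(hydroxymethyl)-3,3-dimethyl-4-[2-(triethylsilyloxy)propan-2-yl]cyclopentane-1-carboxylate
Product: 21 methyl 2-ethynyl-1-(hydroxymethyl)-3,3-dimethyl-4-[2-(triethylsilyloxy)propan-2-yl]cyclopentane-1-carboxylate (configuration as in 18)
Conditions: dimethyl (1-diazo-2-oxopropyl)phosphonate, K2CO3, MeOH, 0 °C → rt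
Reagents that add atoms: dimethyl (1-diazo-2-oxopropyl)phosphonate, CC(=O)C(=[N+]=[N-])P(=O)(OC)OC
Why: Ohira–Bestmann (Seyferth–Gilbert) homologation turns the aldehyde into the terminal alkyne C10≡C7 under mild carbonate conditions, and the drawn C11 epimer, with its substituent trans to the larger groups on both neighbours, is also the one favoured if C11 equilibrates.

Step 12
Reactants: 21 methyl 2-ethynyl-1-(hydroxymethyl)-3,3-dimethyl-4-[2-(triethylsilyloxy)propan-2-yl]cyclopentane-1-carboxylate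
Product: 23 methyl 1-(hydroxymethyl)-2-(3-hydroxy-3-methylbut-1-yn-1-yl)-3,3-dimethyl-4-[2-(triethylsilyloxy)propan-2-yl]cyclopentane-1-carboxylate (configuration as in 18), via magnesium alkynide 22 (not isolated)
Conditions: EtMgBr (2.2 equiv), THF, 0 °C → rt; then acetone, 0 °C
Reagents that add atoms: acetone, CC(C)=O
Why: the bromomagnesium acetylide adds to acetone to give the tertiary propargylic alcohol (C8), and the neopentyl ester on the quaternary C3 should not compete.

Step 13
Reactants: 23 methyl 1-(hydroxymethyl)-2-(3-hydroxy-3-methylbut-1-yn-1-yl)-3,3-dimethyl-4-[2-(triethylsilyloxy)propan-2-yl]cyclopentane-1-carboxylate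
Product: 24 methyl 1-formyl-2-(3-hydroxy-3-methylbut-1-yn-1-yl)-3,3-dimethyl-4-[2-(triethylsilyloxy)propan-2-yl]cyclopentane-1-carboxylate (C4 aldehyde; configuration as in 18)
Conditions: Dess–Martin periodinane, NaHCO3, CH2Cl2, 0 °C → rt
Reagents that add atoms: none
Why: Dess–Martin oxidation of the neopentyl primary alcohol gives the non-enolisable C4 aldehyde, the tertiary propargylic alcohol cannot be oxidised, and the primary hydroxyl is removed before the gold step, where it could add to the alkyne.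

Step 14
Reactants: 24 methyl 1-formyl-2-(3-hydroxy-3-methylbut-1-yn-1-yl)-3,3-dimethyl-4-[2-(triethylsilyloxy)propan-2-yl]cyclopentane-1-carboxylate
Product: 25 methyl 1-formyl-3,3-dimethyl-2-(3-methylbut-2-enoyl)-4-[2-(triethylsilyloxy)propan-2-yl]cyclopentane-1-carboxylate (C10 acyl cis to CO2Me; trans to the C13 side chain)
Conditions: Ph3PAuNTf2 (2 mol %), MeOH (1 equiv), toluene, rt
Reagents that add atoms: none
Why: gold-catalysed Meyer–Schuster rearrangement (1,3-hydroxyl shift through the allenol) gives the β,β-dimethyl enone with its carbonyl at C10 and never passes through a C10 alkoxide that could lactonise onto the cis C3 ester.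

Step 15
Reactants: 25 methyl 1-formyl-3,3-dimethyl-2-(3-methylbut-2-enoyl)-4-[2-(triethylsilyloxy)propan-2-yl]cyclopentane-1-carboxylate; 26 but-3-en-2-one
Product: 27 Morita–Baylis–Hillman adduct: C3 carries CH(OH)–C(=CH2)–C(=O)CH3 (C4–C5(=C6)–C9–C1) in place of the formyl group of 25
Conditions: DABCO (50 mol %), 26 (5 equiv), MeOH–dioxane, rt
Reagents that add atoms: none
Why: Morita–Baylis–Hillman reaction in which the DABCO–butenone zwitterion adds to the aldehyde, activated by its α-ester, while the β,β-disubstituted enone is too hindered for the amine; the new C4 centre is uncontrolled and is removed in step 25.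

Step 16
Reactants: 27 Morita–Baylis–Hillman adduct
Product: 28 C4 triethylsilyl ether of 27
Conditions: Et3SiOTf, 2,6-lutidine, CH2Cl2, −78 °C
Reagents that add atoms: triethylsilyl trifluoromethanesulfonate, CC[Si](CC)(CC)OS(=O)(=O)C(F)(F)F
Why: O-silylation of the secondary allylic alcohol with a base too weak to enolise either ketone.

Step 17
Reactants: 28 C4 triethylsilyl ether of 27
Product: 30 silyloxydiene: C3 carries CH(OSiEt3)–C(=CH2)–C(OSiMe2t-Bu)=CH2 (C6=C5–C9=C1) and C11 carries the 3-methylbut-2-enoyl group (C10, C7=C8), via lithium dienolate 29 (not isolated)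
Conditions: LiN(SiMe3)2 (1.05 equiv), THF, −78 °C; then t-BuMe2SiOTf, −78 °C
Reagents that add atoms: tert-butyldimethylsilyl trifluoromethanesulfonate, CC(C)(C)[Si](C)(C)OS(=O)(=O)C(F)(F)F
Why: kinetic deprotonation of the acetyl methyl group (the C10 ketone offers only the shielded C11–H and vinylogous γ-hydrogens) and O-silylation give the 2-silyloxy-1,3-diene.

Step 18
Reactants: 30 silyloxydiene
Product: 31 bicyclo[4.3.1]decene cycloadduct (C5=C9 bridgehead tert-butyldimethylsilyl enol ether; C10 ketone; C3 methyl ester; C4 triethylsilyl ether; cyclopentane trans-fused at C3–C11; C7 as in the target)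
Conditions: Et2AlCl (30 mol %), CH2Cl2, −78 → −20 °C
Reagents that add atoms: none
Why: Et2AlCl binds the C10 carbonyl and lowers the LUMO of the β,β-dimethyl enone, so that the nucleophilic diene terminus C1 attacks the β-carbon C8 while C7 bonds to C6 in a concerted, asynchronous [4+2] cycloaddition (a Mukaiyama–Michael/Michael sequence through the same complex would give the same product). The closest known reaction type is the Lewis-acid-promoted type 2 intramolecular Diels–Alder reaction of 2-substituted dienes with a four-atom tether, which gives bridgehead-alkene bicyclo[4.3.1]decenes. The cyclohexene C5–C6–C7–C8–C1–C9 is closed by the cycloaddition itself, and the seven-membered ring C5–C4–C3–C11–C10–C7–C6 closes with it in the bridged mode, the only one the tether from C5 allows, so regiochemistry needs no further control and the silyl enol ether ends at the bridgehead. The one new stereocentre, C7, is set by the face of C7=C8 that the diene reaches: the trans-disubstituted cyclopentane fixes the sign of the C4–C3–C11–C10 torsion, and with the s-cis enone held planar the tether should reach the diene with C14 and C12 turned outward and the C3 ester on the side of C9–C1. This facial preference is argued from the tether geometry only and is the main uncertainty of the route. The ester is a much weaker Lewis base than the enone, and the hindered silyl enol ether should survive substoichiometric Et2AlCl at low temperature.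

Step 19
Reactants: 31 bicyclo[4.3.1]decene cycloadduct
Product: 34 C10 S-methyl xanthate of the cycloadduct (C10–O on the face of C8 and the C3 ester), via lithium alkoxide 32 (not isolated), via lithium xanthate 33 (not isolated)
Conditions: LiBH(s-Bu)3, THF, −78 °C; then CS2, −78 → 0 °C; then MeI, 0 °C
Reagents that add atoms: carbon disulfide, S=C=S; iodomethane, CI
Why: hydride should add to the C10 ketone from the open face (the other is flanked by the C8 and C12 gem-dimethyl groups), and the alkoxide is trapped at once as the xanthate before it can lactonise onto the cis C3 ester; the C10 centre is removed in step 20.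

Step 20
Reactants: 34 C10 S-methyl xanthate of the cycloadduct
Product: 35 C10-deoxygenated bridgehead silyl enol ether (C10 is CH2)
Conditions: Bu3SnH, AIBN (cat.), toluene, 90 °C
Reagents that add atoms: none
Why: Barton–McCombie deoxygenation through the secondary C10 radical, to which the silyl enol ether, the ester and the silyl ethers are inert.

Step 21
Reactants: 35 C10-deoxygenated bridgehead silyl enol ether; 36 geranyl bromide
Product: 38 C5-geranyl C9 ketone (bicyclo[4.3.1]decan-9-one; C3 methyl ester; C4 triethylsilyl ether), via sulfonium enolate 37 (not isolated)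
Conditions: tris(dimethylamino)sulfonium difluorotrimethylsilicate, 36, THF, −78 → −20 °C
Reagents that add atoms: none
Why: fluoride cleaves only the silyl enol ether, and the regiodefined bridgehead enolate is C-alkylated by the allylic bromide (SN2); as a bridgehead, C5 can take the geranyl group only on its outer face.

Step 22
Reactants: 38 C5-geranyl C9 ketone
Product: 40 homoadamantane-2,9-dione (C1–H bridgehead; C4 triethylsilyl ether; tertiary triethylsilyl ether), via lithium enolate 39 (not isolated)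
Conditions: LiN(i-Pr)2 (1.3 equiv), THF, −78 → −20 °C; then aq NH4Cl, −78 °C
Reagents that add atoms: none
Why: intramolecular Claisen condensation, in which C1 is the only enolisable position of the C9 ketone and its kinetic enolate attacks the C3 ester (C2) held above it, closes the six-membered trione ring (6-exo-trig); C1 becomes a bridgehead fixed by the cage.

Step 23
Reactants: 40 homoadamantane-2,9-dione
Product: 42 C1-benzoyl homoadamantane-2,9-dione bis(triethylsilyl) ether, via bridgehead organolithium 41 (not isolated)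
Conditions: lithium 2,2,6,6-tetramethylpiperidide, THF, −78 °C; then PhCOCl, −78 → −40 °C
Reagents that add atoms: benzoyl chloride, O=C(Cl)c1ccccc1
Why: bridgehead deprotonation of C1, acidified by the flanking C9 and C2 carbonyls, and C-acylation with the acid chloride is the known way to bridgehead acyl groups in bicyclo[3.3.1]nonane polyketones and occurs with retention because the bridgehead cannot invert.

Step 24
Reactants: 42 C1-benzoyl homoadamantane-2,9-dione bis(triethylsilyl) ether
Product: 43 C4 secondary alcohol with free tertiary alcohol (4-hydroxy-1-benzoyl-2,9-dione)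
Conditions: HF·pyridine, pyridine, THF, 0 °C → rt
Reagents that add atoms: none
Why: acidic fluoride should remove both triethylsilyl ethers without the retro-Claisen cleavage that basic fluoride could cause in the β-tricarbonyl array.

Step 25
Reactants: 43 C4 secondary alcohol
Product: 44 CNP0164095.2
Conditions: Dess–Martin periodinane, NaHCO3, CH2Cl2, rt
Reagents that add atoms: none
Why: Dess–Martin oxidation of the secondary C4 alcohol gives the third ring ketone, and the tertiary alcohol, the geranyl alkenes and the tricarbonyl unit should be untouched under buffered neutral conditions.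

**Compound list**

1 | 3,3-dimethylpent-4-enoic acid | C=CC(C)(C)CC(=O)O | starting material
2 | (4S)-4-benzyl-1,3-oxazolidin-2-one | O=C1N[C@@H](Cc2ccccc2)CO1 | starting material
3 | 3,3-dimethylpent-4-enoic pivalic anhydride | C=CC(C)(C)CC(=O)OC(=O)C(C)(C)C | intermediate (not isolated)
4 | (4S)-4-benzyl-3-(3,3-dimethylpent-4-enoyl)-1,3-oxazolidin-2-one | C=CC(C)(C)CC(=O)N1[C@@H](Cc2ccccc2)COC1=O | intermediate
5 | 2,3-dibromoprop-1-ene | C=C(Br)CBr | starting material
6 | sodium (Z)-enolate of 4 | [Na+].[O-]/C(=C\C(C)(C)C=C)N1[C@@H](Cc2ccccc2)COC1=O | intermediate (not isolated)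
7 | (4S)-4-benzyl-3-[(2S)-2-(2-bromoprop-2-en-1-yl)-3,3-dimethylpent-4-enoyl]-1,3-oxazolidin-2-one | C=CC(C)(C)[C@H](CC(Br)=C)C(=O)N1[C@@H](Cc2ccccc2)COC1=O | intermediate
8 | methyl (2S)-2-(2-bromoprop-2-en-1-yl)-3,3-dimethylpent-4-enoate | C=CC(C)(C)[C@H](CC(Br)=C)C(=O)OC | intermediate
9 | (3S)-3-(2-bromoprop-2-en-1-yl)-4,4-dimethylhex-5-en-2-one | C=CC(C)(C)[C@H](CC(Br)=C)C(C)=O | intermediate (not isolated)
10 | (3S)-3-(2-bromoprop-2-en-1-yl)-2,4,4-trimethylhex-5-en-2-ol | C=CC(C)(C)[C@H](CC(Br)=C)C(C)(C)O | intermediate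
11 | {[(3S)-3-(2-bromoprop-2-en-1-yl)-2,4,4-trimethylhex-5-en-2-yl]oxy}triethylsilane | C=CC(C)(C)[C@H](CC(Br)=C)C(C)(C)O[Si](CC)(CC)CC | intermediate
12 | vinyllithium from 11 (Li in place of Br) | C=CC(C)(C)[C@H](CC([Li])=C)C(C)(C)O[Si](CC)(CC)CC | intermediate (not isolated)
13 | methyl (4S)-5,5-dimethyl-2-methylidene-4-[2-(triethylsilyloxy)propan-2-yl]hept-6-enoate | C=CC(C)(C)[C@H](CC(=C)C(=O)OC)C(C)(C)O[Si](CC)(CC)CC | intermediate
14 | methyl (4S)-3,3-dimethyl-4-[2-(triethylsilyloxy)propan-2-yl]cyclopent-1-ene-1-carboxylate | COC(=O)C1=CC(C)(C)[C@@H](C(C)(C)O[Si](CC)(CC)CC)C1 | intermediate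
15 | methyl trimethylsilyl ketene acetal of 16 | C=C[C@@H]1C(C)(C)[C@@H](C(C)(C)O[Si](CC)(CC)CC)CC1=C(OC)O[Si](C)(C)C | intermediate (not isolated)
16 | methyl (1R,2S,4S)-2-ethenyl-3,3-dimethyl-4-[2-(triethylsilyloxy)propan-2-yl]cyclopentane-1-carboxylate | C=C[C@@H]1C(C)(C)[C@@H](C(C)(C)O[Si](CC)(CC)CC)C[C@H]1C(=O)OC | intermediate
17 | lithium enolate of 16 | [Li+].C=C[C@@H]1C(C)(C)[C@@H](C(C)(C)O[Si](CC)(CC)CC)CC1=C([O-])OC | intermediate (not isolated)
18 | methyl (1S,2R,4S)-2-ethenyl-1-(hydroxymethyl)-3,3-dimethyl-4-[2-(triethylsilyloxy)propan-2-yl]cyclopentane-1-carboxylate | C=C[C@@H]1C(C)(C)[C@@H](C(C)(C)O[Si](CC)(CC)CC)C[C@]1(CO)C(=O)OC | intermediate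
19 | ozonide (1,2,4-trioxolane) of 18 | C1(OCOO1)[C@@H]2C(C)(C)[C@@H](C(C)(C)O[Si](CC)(CC)CC)C[C@]2(CO)C(=O)OC | intermediate (not isolated)
20 | methyl 2-formyl-1-(hydroxymethyl)-3,3-dimethyl-4-[2-(triethylsilyloxy)propan-2-yl]cyclopentane-1-carboxylate (configuration as in 18) | O=C[C@@H]1C(C)(C)[C@@H](C(C)(C)O[Si](CC)(CC)CC)C[C@]1(CO)C(=O)OC | intermediate
21 | methyl 2-ethynyl-1-(hydroxymethyl)-3,3-dimethyl-4-[2-(triethylsilyloxy)propan-2-yl]cyclopentane-1-carboxylate (configuration as in 18) | C#C[C@@H]1C(C)(C)[C@@H](C(C)(C)O[Si](CC)(CC)CC)C[C@]1(CO)C(=O)OC | intermediate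
22 | bis(bromomagnesium) alkynide alkoxide of 21 | Br[Mg]C#C[C@@H]1C(C)(C)[C@@H](C(C)(C)O[Si](CC)(CC)CC)C[C@]1(CO[Mg]Br)C(=O)OC | intermediate (not isolated)
23 | methyl 1-(hydroxymethyl)-2-(3-hydroxy-3-methylbut-1-yn-1-yl)-3,3-dimethyl-4-[2-(triethylsilyloxy)propan-2-yl]cyclopentane-1-carboxylate | CC(C)(O)C#C[C@@H]1C(C)(C)[C@@H](C(C)(C)O[Si](CC)(CC)CC)C[C@]1(CO)C(=O)OC | intermediate
24 | methyl 1-formyl-2-(3-hydroxy-3-methylbut-1-yn-1-yl)-3,3-dimethyl-4-[2-(triethylsilyloxy)propan-2-yl]cyclopentane-1-carboxylate | CC(C)(O)C#C[C@@H]1C(C)(C)[C@@H](C(C)(C)O[Si](CC)(CC)CC)C[C@]1(C=O)C(=O)OC | intermediate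
25 | methyl 1-formyl-3,3-dimethyl-2-(3-methylbut-2-enoyl)-4-[2-(triethylsilyloxy)propan-2-yl]cyclopentane-1-carboxylate | CC(C)=CC(=O)[C@@H]1C(C)(C)[C@@H](C(C)(C)O[Si](CC)(CC)CC)C[C@]1(C=O)C(=O)OC | intermediate
26 | but-3-en-2-one | C=CC(C)=O | starting material
27 | Morita–Baylis–Hillman adduct (C4 carbinol; C5 methylidene; C9 methyl ketone) | CC(C)=CC(=O)[C@@H]1C(C)(C)[C@@H](C(C)(C)O[Si](CC)(CC)CC)C[C@]1([C@@H](O)C(=C)C(C)=O)C(=O)OC | intermediate
28 | C4 triethylsilyl ether of 27 | CC(C)=CC(=O)[C@@H]1C(C)(C)[C@@H](C(C)(C)O[Si](CC)(CC)CC)C[C@]1([C@@H](O[Si](CC)(CC)CC)C(=C)C(C)=O)C(=O)OC | intermediate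
29 | lithium dienolate of 28 (C9 enolate) | [Li+].CC(C)=CC(=O)[C@@H]1C(C)(C)[C@@H](C(C)(C)O[Si](CC)(CC)CC)C[C@]1([C@@H](O[Si](CC)(CC)CC)C(=C)C(=C)[O-])C(=O)OC | intermediate (not isolated)
30 | silyloxydiene tethered through the cyclopentane to the dimethylvinyl ketone (Diels–Alder precursor) | CC(C)=CC(=O)[C@@H]1C(C)(C)[C@@H](C(C)(C)O[Si](CC)(CC)CC)C[C@]1([C@@H](O[Si](CC)(CC)CC)C(=C)C(=C)O[Si](C)(C)C(C)(C)C)C(=O)OC | intermediate
31 | bicyclo[4.3.1]decene cycloadduct with bridgehead silyl enol ether and C10 ketone | C1(=C(O[Si](C)(C)C(C)(C)C)CC2(C)C)C[C@H]2C(=O)[C@@H]3C(C)(C)[C@@H](C(C)(C)O[Si](CC)(CC)CC)C[C@@]3(C(=O)OC)[C@H]1O[Si](CC)(CC)CC | intermediate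
32 | lithium C10 alkoxide of the cycloadduct | [Li+].C1(=C(O[Si](C)(C)C(C)(C)C)CC2(C)C)C[C@H]2[C@H]([O-])[C@@H]3C(C)(C)[C@@H](C(C)(C)O[Si](CC)(CC)CC)C[C@@]3(C(=O)OC)[C@H]1O[Si](CC)(CC)CC | intermediate (not isolated)
33 | lithium C10 xanthate | [Li+].C1(=C(O[Si](C)(C)C(C)(C)C)CC2(C)C)C[C@H]2[C@H](OC(=S)[S-])[C@@H]3C(C)(C)[C@@H](C(C)(C)O[Si](CC)(CC)CC)C[C@@]3(C(=O)OC)[C@H]1O[Si](CC)(CC)CC | intermediate (not isolated)
34 | C10 S-methyl xanthate of the cycloadduct | C1(=C(O[Si](C)(C)C(C)(C)C)CC2(C)C)C[C@H]2[C@H](OC(=S)SC)[C@@H]3C(C)(C)[C@@H](C(C)(C)O[Si](CC)(CC)CC)C[C@@]3(C(=O)OC)[C@H]1O[Si](CC)(CC)CC | intermediate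
35 | C10-deoxygenated bridgehead silyl enol ether | C1(=C(O[Si](C)(C)C(C)(C)C)CC2(C)C)C[C@H]2C[C@@H]3C(C)(C)[C@@H](C(C)(C)O[Si](CC)(CC)CC)C[C@@]3(C(=O)OC)[C@H]1O[Si](CC)(CC)CC | intermediate
36 | geranyl bromide, (2E)-1-bromo-3,7-dimethylocta-2,6-diene | CC(C)=CCC/C(C)=C/CBr | starting material
37 | tris(dimethylamino)sulfonium bridgehead enolate | CN(C)[S+](N(C)C)N(C)C.C1(=C([O-])CC2(C)C)C[C@H]2C[C@@H]3C(C)(C)[C@@H](C(C)(C)O[Si](CC)(CC)CC)C[C@@]3(C(=O)OC)[C@H]1O[Si](CC)(CC)CC | intermediate (not isolated)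
38 | C5-geranyl C9 ketone with C3 methyl ester | CC(C)=CCC/C(C)=C/C[C@@]1(C(=O)CC2(C)C)C[C@H]2C[C@@H]3C(C)(C)[C@@H](C(C)(C)O[Si](CC)(CC)CC)C[C@@]3(C(=O)OC)[C@H]1O[Si](CC)(CC)CC | intermediate
39 | lithium C9/C1 enolate of 38 | [Li+].CC(C)=CCC/C(C)=C/C[C@@]1(C([O-])=CC2(C)C)C[C@H]2C[C@@H]3C(C)(C)[C@@H](C(C)(C)O[Si](CC)(CC)CC)C[C@@]3(C(=O)OC)[C@H]1O[Si](CC)(CC)CC | intermediate (not isolated)
40 | homoadamantane-2,9-dione with C1–H, C4 and tertiary triethylsilyl ethers | CC(C)=CCC/C(C)=C/C[C@@]12C[C@H]3C[C@@H]4C(C)(C)[C@@H](C(C)(C)O[Si](CC)(CC)CC)C[C@]4([C@H]1O[Si](CC)(CC)CC)C(=O)[C@@H](C2=O)C3(C)C | intermediate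
41 | C1 bridgehead organolithium of 40 | CC(C)=CCC/C(C)=C/C[C@@]12C[C@H]3C[C@@H]4C(C)(C)[C@@H](C(C)(C)O[Si](CC)(CC)CC)C[C@]4([C@H]1O[Si](CC)(CC)CC)C(=O)[C@@]([Li])(C2=O)C3(C)C | intermediate (not isolated)
42 | C1-benzoyl homoadamantane-2,9-dione bis(triethylsilyl) ether | CC(C)=CCC/C(C)=C/C[C@@]12C[C@H]3C[C@@H]4C(C)(C)[C@@H](C(C)(C)O[Si](CC)(CC)CC)C[C@]4([C@H]1O[Si](CC)(CC)CC)C(=O)[C@@](C(=O)c1ccccc1)(C2=O)C3(C)C | intermediate
43 | C4 alcohol with free tertiary alcohol | CC(C)=CCC/C(C)=C/C[C@@]12C[C@H]3C[C@@H]4C(C)(C)[C@@H](C(C)(C)O)C[C@]4([C@H]1O)C(=O)[C@@](C(=O)c1ccccc1)(C2=O)C3(C)C | intermediate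
44 | CNP0164095.2 | CC(C)=CCC/C(C)=C/C[C@@]12C[C@H]3C[C@@H]4C(C)(C)[C@@H](C(C)(C)O)C[C@]4(C1=O)C(=O)[C@@](C(=O)c1ccccc1)(C2=O)C3(C)C | target

**Step count**

Total steps: 25. Longest linear sequence: 25 steps (the route is fully linear from 1).

**Steps most likely to fail**

Step 18. The cycloaddition may stall because the β,β-dimethyl enone is hindered, the silyl enol ether may be lost to the Lewis acid before it reacts, or the diene may reach the wrong face of C7=C8. The fallback replaces the neutral cycloaddition by an anion-accelerated, stepwise Michael–Michael ring closure. It sets out from 30, which with anhydrous tetrabutylammonium difluorotriphenylsilicate in THF at −78 °C should give the tetrabutylammonium dienolate F1. Its carbon C1 should add to C8 and the resulting C7 enolate to C6, giving the tetrabutylammonium bridgehead enolate F2. Trapping with t-BuMe2SiCl comes back to the route at 31.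

Step 15. The amine-catalysed coupling may fail because the aldehyde sits on a quaternary carbon and butenone oligomerises faster than its zwitterion adds. The fallback replaces nucleophilic catalysis by a stoichiometric conjugate addition/aldol/elimination sequence. It sets out from 25: Me2AlSPh and 26 in CH2Cl2 at −78 °C should give, through the aluminium enolate of the thiolate adduct, the β-phenylthio aldol adduct F3. mCPBA at −78 °C should give the sulfoxide F4, and its syn-elimination on warming in toluene comes back to the route at 27.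

Step 22. The condensation may stop or reverse (retro-Claisen cleavage by LiOMe, or O-acylation to an enol lactone), because the product cannot be stabilised as a conjugated enolate. The fallback closes the same C1–C2 bond by aldol addition and then oxidises. It sets out from 38: LiAlH4 in THF should reduce the ketone and the ester to the diol F5, Dess–Martin periodinane should oxidise both alcohols to the keto aldehyde F6, and KN(SiMe3)2 at −78 °C should add the C1 enolate to the C2 aldehyde to give the β-hydroxy ketone F7. A second Dess–Martin oxidation comes back to the route at 40.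

**Further compounds**

F1 | step 18 | tetrabutylammonium dienolate of 30 | CCCC[N+](CCCC)(CCCC)CCCC.CC(C)=CC(=O)[C@@H]1C(C)(C)[C@@H](C(C)(C)O[Si](CC)(CC)CC)C[C@]1([C@@H](O[Si](CC)(CC)CC)C(=C)C(=C)[O-])C(=O)OC
F2 | step 18 | tetrabutylammonium bridgehead enolate of the cycloadduct | CCCC[N+](CCCC)(CCCC)CCCC.C1(=C([O-])CC2(C)C)C[C@H]2C(=O)[C@@H]3C(C)(C)[C@@H](C(C)(C)O[Si](CC)(CC)CC)C[C@@]3(C(=O)OC)[C@H]1O[Si](CC)(CC)CC
F3 | step 15 | β-phenylthio aldol adduct of 25 and 26 | CC(C)=CC(=O)[C@@H]1C(C)(C)[C@@H](C(C)(C)O[Si](CC)(CC)CC)C[C@]1([C@@H](O)C(CSc2ccccc2)C(C)=O)C(=O)OC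
F4 | step 15 | sulfoxide of F3 | CC(C)=CC(=O)[C@@H]1C(C)(C)[C@@H](C(C)(C)O[Si](CC)(CC)CC)C[C@]1([C@@H](O)C(CS(=O)c2ccccc2)C(C)=O)C(=O)OC
F5 | step 22 | C9 alcohol and C2 primary alcohol (diol from 38) | CC(C)=CCC/C(C)=C/C[C@@]1(C(O)CC2(C)C)C[C@H]2C[C@@H]3C(C)(C)[C@@H](C(C)(C)O[Si](CC)(CC)CC)C[C@@]3(CO)[C@H]1O[Si](CC)(CC)CC
F6 | step 22 | C9 ketone C2 aldehyde | CC(C)=CCC/C(C)=C/C[C@@]1(C(=O)CC2(C)C)C[C@H]2C[C@@H]3C(C)(C)[C@@H](C(C)(C)O[Si](CC)(CC)CC)C[C@@]3(C=O)[C@H]1O[Si](CC)(CC)CC
F7 | step 22 | homoadamantane C2 carbinol C9 ketone (aldol product) | CC(C)=CCC/C(C)=C/C[C@@]12C[C@H]3C[C@@H]4C(C)(C)[C@@H](C(C)(C)O[Si](CC)(CC)CC)C[C@]4([C@H]1O[Si](CC)(CC)CC)C(O)[C@@H](C2=O)C3(C)C
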